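The plan rests on cutting ring B of galbulin at C1–ring C and at C2–C3. The three adjacent stereocentres C1, C2 and C3 are mutually trans, which means an aryl group delivered to C1 of a cinnamate-type enoate generates a C2 enolate positioned to attack an acceptor hung on C3 and close ring B in its all-equatorial chair. A single chiral-diene rhodium-catalysed arylation–Michael cascade thus makes two C–C bonds, ring B and all three stereocentres. Its substrate is an achiral ring A veratrole bearing ortho E-acrylate and E-3-(phenylsulfonyl)allyl arms; the ester and sulfonylmethyl carbons later become the two methyls.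

Key step: step 4

Numbering: tetralin numbering is used throughout (C1 carries ring C, C2 and C3 the methyls, C4 is the CH2; ring A is the dimethoxybenzo ring, ring B the carbocycle closed in step 4, ring C the pendant aryl).

Assumption: (R,R)-Ph-bod* is taken to deliver ring C to the enoate face that gives 1S, by analogy with its facial preference on enones; should the opposite sense result, the (S,S)-ligand is used and nothing else changes.

Descriptor note: C2 is 2R in 10–13 and 2S in 14 only because CIP priorities change; no centre is inverted after step 4.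

Step 1
Reactants: 1 2-bromo-4,5-dimethoxybenzaldehyde; 2 methyl (triphenylphosphoranylidene)acetate
Product: 3 methyl (E)-3-(2-bromo-4,5-dimethoxyphenyl)acrylate
Conditions: toluene, 90 °C
Reagents that add atoms: none
Why: Wittig olefination with a stabilised ylide gives the E-enoate through the less crowded oxaphosphetane and leaves the aryl bromide untouched.

Step 2
Reactants: 3 methyl (E)-3-(2-bromo-4,5-dimethoxyphenyl)acrylate; 4 allyltributylstannane
Product: 5 methyl (E)-3-(2-allyl-4,5-dimethoxyphenyl)acrylate
Conditions: Pd(PPh3)4 (5 mol%), toluene, 110 °C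
Reagents that add atoms: none
Why: Stille coupling, in which zerovalent palladium inserts into the C–Br bond activated by the ortho enoate, tin transfers the allyl group and reductive elimination gives the allylarene under neutral conditions that spare the enoate.

Step 3
Reactants: 5 methyl (E)-3-(2-allyl-4,5-dimethoxyphenyl)acrylate; 6 phenyl vinyl sulfone
Product: 7 methyl (E)-3-{4,5-dimethoxy-2-[(E)-3-(phenylsulfonyl)prop-2-en-1-yl]phenyl}acrylate
Conditions: 6 (3 equiv), second-generation Grubbs catalyst [RuCl2(=CHPh)(PCy3)(H2IMes)] (5 mol%), 1,4-benzoquinone (10 mol%), CH2Cl2, 40 °C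
Reagents that add atoms: none
Why: Olefin cross-metathesis of a readily initiating terminal allylarene with an electron-poor vinyl sulfone that does not homodimerise should give the E-vinyl sulfone, while the conjugated disubstituted enoate alkene is a far poorer metathesis partner and benzoquinone suppresses double-bond migration.

Step 4
Reactants: 7 methyl (E)-3-{4,5-dimethoxy-2-[(E)-3-(phenylsulfonyl)prop-2-en-1-yl]phenyl}acrylate; 8 3,4-dimethoxyphenylboronic acid
Product: 10 methyl (1S,2R,3R)-1-(3,4-dimethoxyphenyl)-6,7-dimethoxy-3-[(phenylsulfonyl)methyl]-1,2,3,4-tetrahydronaphthalene-2-carboxylate, via rhodium enolate 9 (not isolated)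
Conditions: 8 (2.5 equiv), [RhCl(C2H4)2]2 (2.5 mol%), (1R,4R)-2,5-diphenylbicyclo[2.2.2]octa-2,5-diene [(R,R)-Ph-bod*] (5.5 mol%), KOH (10 mol%), dioxane/H2O (20:1), 40 °C
Reagents that add atoms: none
Why: Proposed new method: transmetalation of 8 to the hydroxo(diene) complex of monovalent rhodium gives an arylrhodium species that inserts the enoate alkene of 7 to place ring C on C1 and leave rhodium enolate 9, whose C2 carbon then adds to the sulfone-remote alkene carbon (C3) of the tethered vinyl sulfone before water protonates the α-sulfonyl carbon and returns the hydroxorhodium catalyst. The closest known reaction type is the rhodium-catalysed tandem conjugate addition of arylboronic acids and Michael cyclisation of tethered bis-enones; an ester-derived rhodium enolate closing onto a vinyl sulfone has not been shown, hence the label. Ring B closes in a 6-exo-trig mode through a chair-like transition state fused to ring A. C1 is set by the chiral diene, which shields one enantioface of the enoate during aryl migration, while C2 and C3 are set relative to C1 by the transition state that keeps the C1 aryl group, the C2 ester and the C3 sulfonylmethyl arm equatorial, and the C2 centre stays correctable by ester epimerisation. The step needs the arylrhodium to choose the enoate over the vinyl sulfone, which the substrate secures because a β-alkyl phenyl vinyl sulfone without a coordinating group is a poor acceptor for arylrhodium whereas it is still electrophilic enough for the tethered enolate. It also needs the vinyl sulfone to stay out of conjugation with ring A, which the low hydroxide charge buffered by excess boronic acid is meant to secure.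

Step 5
Reactants: 10 methyl (1S,2R,3R)-1-(3,4-dimethoxyphenyl)-6,7-dimethoxy-3-[(phenylsulfonyl)methyl]-1,2,3,4-tetrahydronaphthalene-2-carboxylate
Product: 11 [(1S,2R,3R)-1-(3,4-dimethoxyphenyl)-6,7-dimethoxy-3-[(phenylsulfonyl)methyl]-1,2,3,4-tetrahydronaphthalen-2-yl]methanol
Conditions: LiAlH4, THF, 0 °C
Reagents that add atoms: none
Why: Hydride reduction of the methyl ester to the primary alcohol is much faster than enolisation at C2 and at 0 °C leaves the alkyl aryl sulfone untouched.

Step 6
Reactants: 11 [(1S,2R,3R)-1-(3,4-dimethoxyphenyl)-6,7-dimethoxy-3-[(phenylsulfonyl)methyl]-1,2,3,4-tetrahydronaphthalen-2-yl]methanol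
Product: 12 [(1S,2R,3R)-1-(3,4-dimethoxyphenyl)-6,7-dimethoxy-3-[(phenylsulfonyl)methyl]-1,2,3,4-tetrahydronaphthalen-2-yl]methyl methanesulfonate
Conditions: MsCl, Et3N, CH2Cl2, 0 °C
Reagents that add atoms: methanesulfonyl chloride, CS(=O)(=O)Cl
Why: O-sulfonylation of an unhindered primary alcohol (mesylation) touches no stereocentre and turns the hydroxyl into a leaving group.

Step 7
Reactants: 12 [(1S,2R,3R)-1-(3,4-dimethoxyphenyl)-6,7-dimethoxy-3-[(phenylsulfonyl)methyl]-1,2,3,4-tetrahydronaphthalen-2-yl]methyl methanesulfonate
Product: 13 (1S,2R,3R)-1-(3,4-dimethoxyphenyl)-6,7-dimethoxy-2-methyl-3-[(phenylsulfonyl)methyl]-1,2,3,4-tetrahydronaphthalene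
Conditions: LiEt3BH, THF, 0 °C to rt
Reagents that add atoms: none
Why: SN2 displacement of the primary mesylate by the strongly nucleophilic hydride of LiEt3BH suits β-branched primary sulfonates, spares the sulfone and turns the former ester carbon into the C2 methyl.

Step 8
Reactants: 13 (1S,2R,3R)-1-(3,4-dimethoxyphenyl)-6,7-dimethoxy-2-methyl-3-[(phenylsulfonyl)methyl]-1,2,3,4-tetrahydronaphthalene
Product: 14 galbulin [(1S,2S,3R)-1-(3,4-dimethoxyphenyl)-6,7-dimethoxy-2,3-dimethyl-1,2,3,4-tetrahydronaphthalene]
Conditions: Mg turnings, MeOH, 50 °C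
Reagents that add atoms: none
Why: Reductive desulfonylation by single-electron transfer from magnesium cleaves the exocyclic alkyl C–S bond and methanol protonates the resulting carbanion, revealing the C3 methyl without touching a stereocentre or the aryl ethers.

Compound list
1 | 2-bromo-4,5-dimethoxybenzaldehyde | COc1cc(Br)c(C=O)cc1OC | starting material
2 | methyl (triphenylphosphoranylidene)acetate | COC(=O)C=P(c1ccccc1)(c1ccccc1)c1ccccc1 | starting material
3 | methyl (E)-3-(2-bromo-4,5-dimethoxyphenyl)acrylate | COC(=O)/C=C/c1cc(OC)c(OC)cc1Br | intermediate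
4 | allyltributylstannane | C=CC[Sn](CCCC)(CCCC)CCCC | starting material
5 | methyl (E)-3-(2-allyl-4,5-dimethoxyphenyl)acrylate | COC(=O)/C=C/c1cc(OC)c(OC)cc1CC=C | intermediate
6 | phenyl vinyl sulfone | C=CS(=O)(=O)c1ccccc1 | starting material
7 | methyl (E)-3-{4,5-dimethoxy-2-[(E)-3-(phenylsulfonyl)prop-2-en-1-yl]phenyl}acrylate | COC(=O)/C=C/c1cc(OC)c(OC)cc1C/C=C/S(=O)(=O)c1ccccc1 | intermediate
8 | 3,4-dimethoxyphenylboronic acid | COc1ccc(B(O)O)cc1OC | starting material
9 | rhodium enolate of methyl (S)-3-{4,5-dimethoxy-2-[(E)-3-(phenylsulfonyl)prop-2-en-1-yl]phenyl}-3-(3,4-dimethoxyphenyl)propanoate (O-bound form drawn; diene ligand on rhodium omitted) | COC(O[Rh])=C[C@@H](c1ccc(OC)c(OC)c1)c1cc(OC)c(OC)cc1C/C=C/S(=O)(=O)c1ccccc1 | intermediate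
10 | methyl (1S,2R,3R)-1-(3,4-dimethoxyphenyl)-6,7-dimethoxy-3-[(phenylsulfonyl)methyl]-1,2,3,4-tetrahydronaphthalene-2-carboxylate (ring C, ester and sulfonylmethyl all trans) | COc1ccc([C@H]2c3cc(OC)c(OC)cc3C[C@@H](CS(=O)(=O)c3ccccc3)[C@@H]2C(=O)OC)cc1OC | intermediate
11 | [(1S,2R,3R)-1-(3,4-dimethoxyphenyl)-6,7-dimethoxy-3-[(phenylsulfonyl)methyl]-1,2,3,4-tetrahydronaphthalen-2-yl]methanol | COc1ccc([C@H]2c3cc(OC)c(OC)cc3C[C@@H](CS(=O)(=O)c3ccccc3)[C@@H]2CO)cc1OC | intermediate
12 | [(1S,2R,3R)-1-(3,4-dimethoxyphenyl)-6,7-dimethoxy-3-[(phenylsulfonyl)methyl]-1,2,3,4-tetrahydronaphthalen-2-yl]methyl methanesulfonate | COc1ccc([C@H]2c3cc(OC)c(OC)cc3C[C@@H](CS(=O)(=O)c3ccccc3)[C@@H]2COS(C)(=O)=O)cc1OC | intermediate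
13 | (1S,2R,3R)-1-(3,4-dimethoxyphenyl)-6,7-dimethoxy-2-methyl-3-[(phenylsulfonyl)methyl]-1,2,3,4-tetrahydronaphthalene | COc1ccc([C@H]2c3cc(OC)c(OC)cc3C[C@@H](CS(=O)(=O)c3ccccc3)[C@@H]2C)cc1OC | intermediate
14 | galbulin, (1S,2S,3R)-1-(3,4-dimethoxyphenyl)-6,7-dimethoxy-2,3-dimethyl-1,2,3,4-tetrahydronaphthalene (all trans) | COc1ccc([C@H]2c3cc(OC)c(OC)cc3C[C@@H](C)[C@@H]2C)cc1OC | target

Total step count: 8.
Longest linear sequence: 8 steps (1 to 14).

Steps most likely to fail

Step 4. The rhodium enolate may be protonated by water before it reaches the vinyl sulfone. The vinyl sulfone double bond may also migrate into conjugation with ring A, or the aryl group may be transferred to the sulfone-bearing alkene. The fallback sets out from 5 and comes back at 10; it separates the two Michael events and uses known chemistry only. Compound 5, which has no second acceptor, is submitted to the established rhodium/chiral diene conjugate arylation of a cinnamate ester with 8 ([RhCl(C2H4)2]2, (R,R)-Ph-bod*, KOH, dioxane/H2O 10:1, 40 °C). This should give methyl (S)-3-(2-allyl-4,5-dimethoxyphenyl)-3-(3,4-dimethoxyphenyl)propanoate F1 with C1 already set. Cross-metathesis of F1 with 6 under the conditions of step 3, now with no enoate alkene in the molecule, should give methyl (S)-3-{4,5-dimethoxy-2-[(E)-3-(phenylsulfonyl)prop-2-en-1-yl]phenyl}-3-(3,4-dimethoxyphenyl)propanoate F2. This is also the compound that premature protonation in step 4 would leave, so such material can be fed in here. Intramolecular Michael addition of the ester enolate to the vinyl sulfone under equilibrating conditions (NaOMe, MeOH/THF, 50 °C; 6-exo-trig) then closes ring B. Reversible proton transfer lets any conjugated allyl sulfone isomer re-enter through the vinyl sulfone and settles C2, so the all-equatorial tetralin 10 is the expected sink.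

Step 3. The ruthenium alkylidene formed at the allyl terminus may ring-close onto the enoate alkene, giving an indene with loss of the acrylate unit. A ruthenium hydride may also move the allyl double bond into conjugation before metathesis. The fallback sets out from 1 and comes back at 7; it runs the metathesis before any enoate exists. Stille allylation of 1 with 4 (Pd(PPh3)4, toluene, 110 °C) should give 2-allyl-4,5-dimethoxybenzaldehyde F3. Cross-metathesis of F3 with 6 (second-generation Grubbs catalyst, CH2Cl2, 40 °C) should give (E)-4,5-dimethoxy-2-[3-(phenylsulfonyl)prop-2-en-1-yl]benzaldehyde F4, with no second alkene available for ring closure. Wittig olefination of F4 with the weakly basic stabilised ylide 2 (CH2Cl2, rt) then installs the E-enoate and gives 7.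

Step 8. Electron transfer from magnesium to an unactivated primary alkyl phenyl sulfone may be too slow, so the C–S bond is cleaved incompletely or not at all. The fallback sets out from 13 and comes back at 14; it replaces electron-transfer cleavage by deoxygenation and hydrogenolysis. The sulfone is deoxygenated with LiAlH4/TiCl4 (THF, −78 °C to rt) to (1S,2R,3R)-1-(3,4-dimethoxyphenyl)-6,7-dimethoxy-2-methyl-3-[(phenylsulfanyl)methyl]-1,2,3,4-tetrahydronaphthalene F5. Hydrogenolysis of both C–S bonds of F5 with Raney Ni (EtOH, reflux) then gives 14.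

Further compounds
F1 | step 4 | methyl (S)-3-(2-allyl-4,5-dimethoxyphenyl)-3-(3,4-dimethoxyphenyl)propanoate | COC(=O)C[C@@H](c1ccc(OC)c(OC)c1)c1cc(OC)c(OC)cc1CC=C
F2 | step 4 | methyl (S)-3-{4,5-dimethoxy-2-[(E)-3-(phenylsulfonyl)prop-2-en-1-yl]phenyl}-3-(3,4-dimethoxyphenyl)propanoate | COC(=O)C[C@@H](c1ccc(OC)c(OC)c1)c1cc(OC)c(OC)cc1C/C=C/S(=O)(=O)c1ccccc1
F3 | step 3 | 2-allyl-4,5-dimethoxybenzaldehyde | C=CCc1cc(OC)c(OC)cc1C=O
F4 | step 3 | (E)-4,5-dimethoxy-2-[3-(phenylsulfonyl)prop-2-en-1-yl]benzaldehyde | O=Cc1cc(OC)c(OC)cc1C/C=C/S(=O)(=O)c1ccccc1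
F5 | step 8 | (1S,2R,3R)-1-(3,4-dimethoxyphenyl)-6,7-dimethoxy-2-methyl-3-[(phenylsulfanyl)methyl]-1,2,3,4-tetrahydronaphthalene | COc1ccc([C@H]2c3cc(OC)c(OC)cc3C[C@@H](CSc3ccccc3)[C@@H]2C)cc1OC
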